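**Strategy.** The route rests on building the B ring (C1'–C6') instead of substituting a resorcinol. Its C2'–C3' edge, carrying one oxygen and the geranyl group, comes from a siloxyalkyne; C4'(O)–C5'(prenyl)–C6'–C1' comes from a 4-prenylcyclobutenone. One thermal operation forms C3'–C4' and C1'–C2', closes the six-membered ring, and delivers the C2' and C4' oxygens differentiated (silyl ether versus free phenol), with geranyl between them, prenyl at C5' and C1'–H open. C1' is then borylated and joined to C2 of an 8-prenylchromone (A/C rings) by rhodium-catalysed asymmetric 1,4-addition, which sets C2. Enolate hydroxylation sets C3 trans, and acid removes the MOM groups.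

Key step: step 5

Abbreviations: geranyl = (2E)-3,7-dimethylocta-2,6-dien-1-yl; prenyl = 3-methylbut-2-en-1-yl; MOM = methoxymethyl; TIPS = triisopropylsilyl.

Remark: the facial sense of the rhodium-catalysed addition in step 12 is assigned from the model established for cyclic enones with atropisomeric bisphosphines; should it not transfer to chromone 28, the ligand antipode is used.

**Step 1**
Reactants: 1 5-methylhex-4-enoic acid; 2 ethoxyacetylene
Product: 5 (±)-3-ethoxy-4-prenylcyclobut-2-en-1-one, via 5-methylhex-4-enoyl chloride 3 (not isolated), via prenylketene 4 (not isolated)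
Conditions: (COCl)2, cat. DMF, CH2Cl2, 0 °C to rt, evaporate; then 2 (excess), Et3N (slow addition), Et2O, rt
Reagents that add atoms: none
Why: Dehydrochlorination of the acid chloride gives the aldoketene in the presence of the ynol ether, and the regioselective ketene–alkyne [2+2] cycloaddition (ketene carbonyl carbon to the unsubstituted alkyne carbon) is the standard entry to 3-ethoxycyclobutenones; C4 forms racemic, which is harmless because it becomes aromatic C5'.

**Step 2**
Reactants: 5 (±)-3-ethoxy-4-prenylcyclobut-2-en-1-one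
Product: 7 (±)-4-prenylcyclobut-2-en-1-one, via cyclobutenol 6 (not isolated)
Conditions: DIBAL-H, CH2Cl2, −78 °C; then 1 M aq. HCl, Et2O, 0 °C
Reagents that add atoms: water, O
Why: 1,2-Reduction of the vinylogous ester followed by acid hydrolysis of the hydroxy enol ether with loss of water and ethanol is a Stork–Danheiser-type 1,3-carbonyl transposition that leaves prenyl on the sp3 carbon C4; migration of the double bond is not expected, since it would pass through an antiaromatic cyclobutadienol.

**Step 3**
Reactants: 8 geranyl bromide; 9 ethynylmagnesium bromide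
Product: 10 (4E)-5,9-dimethyldeca-4,8-dien-1-yne
Conditions: 9 (2 equiv), CuCl (10 mol%), THF, 0 to 50 °C
Reagents that add atoms: none
Why: Copper-catalysed SN2 coupling of an alkynyl Grignard reagent with a primary allylic bromide should give the skipped enyne with the E alkene untouched.

**Step 4**
Reactants: 10 (4E)-5,9-dimethyldeca-4,8-dien-1-yne
Product: 13 geranyl siloxyalkyne [(4E)-5,9-dimethyldeca-4,8-dien-1-yn-1-yl triisopropylsilyl ether], via lithium acetylide 11 (not isolated), via lithium ynolate 12 (not isolated)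
Conditions: n-BuLi (1.0 equiv), THF, −78 °C; add to t-BuOOLi (from t-BuOOH, LiHMDS, THF, −78 °C), then 0 °C; TIPSOTf, −78 to 0 °C
Reagents that add atoms: tert-butyl hydroperoxide (as its lithium salt), CC(C)(C)OO; triisopropylsilyl triflate, CC(C)[Si](C(C)C)(C(C)C)OS(=O)(=O)C(F)(F)F
Why: Julia-type oxidation of a lithium acetylide by lithium tert-butyl peroxide gives the ynolate, which the bulky silyl triflate traps on oxygen (the usual preparation of siloxyalkynes from terminal alkynes); one equivalent of base at −78 °C removes only the acetylenic proton.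

**Step 5**
Reactants: 7 (±)-4-prenylcyclobut-2-en-1-one; 13 geranyl siloxyalkyne
Product: 18 2-geranyl-6-prenyl-3-(triisopropylsilyloxy)phenol, via vinylketene 14 (not isolated), via vinylcyclobutenone 15 (not isolated), via dienylketene 16 (not isolated), via cyclohexadienone 17 (not isolated)
Conditions: slow addition of 7 to 13 (1.3 equiv), degassed toluene, 80 °C, then 110 °C, sealed vessel
Reagents that add atoms: none
Why: Heating opens 7 by a 4π-conrotatory process (C4'–C5' bond broken, prenyl turning outward) to the (E)-vinylketene 14, whose ketene C=C adds [2+2] to the siloxyalkyne and so forms C3'–C4' and C1'–C2' in vinylcyclobutenone 15. A second 4π opening gives dienylketene 16, and the benzene ring is closed by a thermal disrotatory 6π-electrocyclisation that re-forms C4'–C5'; dienone 17 then tautomerises to phenol 18. This is the Danheiser benzannulation in its siloxyalkyne variant, applied to a 4-alkylcyclobutenone. No stereocentre is created, and the racemic C4 of 7 ends as aromatic C5'. The regiochemistry needed (geranyl-bearing carbon to C4', oxygen-bearing carbon to C1') follows from the polarisation of the ynol ether, whose nucleophilic β-carbon attacks the electrophilic ketene carbonyl carbon. Chemoselectivity over the three trisubstituted alkenes rests on the far higher reactivity of the ynol ether toward ketenes, and slow addition keeps the ketene concentration low against dimerisation and O-acylation of the phenol formed.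

**Step 6**
Reactants: 18 2-geranyl-6-prenyl-3-(triisopropylsilyloxy)phenol
Product: 19 2-geranyl-4-prenylbenzene-1,3-diol
Conditions: TBAF, THF, 0 °C; aq. NH4Cl
Reagents that add atoms: none
Why: Fluoride-induced cleavage of an aryl silyl ether is fast and leaves the alkenes untouched.

**Step 7**
Reactants: 19 2-geranyl-4-prenylbenzene-1,3-diol
Product: 20 2-geranyl-1,3-bis(methoxymethoxy)-4-prenylbenzene
Conditions: NaH, MOMCl, DMF, 0 °C to rt
Reagents that add atoms: chloromethyl methyl ether, COCCl
Why: Williamson O-alkylation of both phenoxides with a hard electrophile installs on C2'–O the acetal needed as a metalation director, and sodium hydride in DMF also reaches the hindered C4' hydroxyl.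

**Step 8**
Reactants: 20 2-geranyl-1,3-bis(methoxymethoxy)-4-prenylbenzene
Product: 22 [3-geranyl-2,4-bis(methoxymethoxy)-5-prenylphenyl]boronic acid, via aryllithium 21 (not isolated)
Conditions: n-BuLi, TMEDA, THF, −20 to 0 °C; B(OMe)3, −78 °C to rt; aq. NH4Cl
Reagents that add atoms: trimethyl borate, COB(OC)OC; water, O
Why: Directed ortho-metalation should occur at C1', the only ring C–H ortho to a MOM ether (C6'–H lies between prenyl and C1'), because complex-induced proximity favours ring lithiation over removal of a benzylic-allylic proton; borate trapping and hydrolysis then give the boronic acid.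

**Step 9**
Reactants: 23 2,4,6-trihydroxyacetophenone; 24 prenyl bromide
Product: 25 2,4,6-trihydroxy-3-prenylacetophenone
Conditions: DBU, THF, 0 °C to rt
Reagents that add atoms: none
Why: C-alkylation of the phloroglucinol-type phenoxide by an allylic bromide is known; the two ring C–H positions are equivalent, so only mono- versus polyalkylation has to be controlled by stoichiometry.

**Step 10**
Reactants: 25 2,4,6-trihydroxy-3-prenylacetophenone
Product: 26 2-hydroxy-4,6-bis(methoxymethoxy)-3-prenylacetophenone
Conditions: MOMCl (2.2 equiv), i-Pr2NEt, CH2Cl2, 0 °C to rt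
Reagents that add atoms: chloromethyl methyl ether, COCCl
Why: Acetal protection should take the 4-OH and the less hindered ortho hydroxyl, leaving the hydroxyl that is flanked by prenyl and hydrogen-bonded to the acetyl group.

**Step 11**
Reactants: 26 2-hydroxy-4,6-bis(methoxymethoxy)-3-prenylacetophenone
Product: 28 5,7-bis(methoxymethoxy)-8-prenyl-4H-chromen-4-one, via enaminone 27 (not isolated)
Conditions: DMF-DMA, toluene, 95 °C; concentrate; AcOH, toluene, 60 °C
Reagents that add atoms: N,N-dimethylformamide dimethyl acetal, COC(OC)N(C)C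
Why: Condensation of the methyl ketone with the amide acetal gives the enaminone, and mild acid promotes 6-endo addition of the only free phenol and loss of dimethylamine (enaminone chromone synthesis); because that phenol is the one next to prenyl, the prenyl group ends at C8.

**Step 12**
Reactants: 22 [3-geranyl-2,4-bis(methoxymethoxy)-5-prenylphenyl]boronic acid; 28 5,7-bis(methoxymethoxy)-8-prenyl-4H-chromen-4-one
Product: 29 (2S)-2-[3-geranyl-2,4-bis(methoxymethoxy)-5-prenylphenyl]-5,7-bis(methoxymethoxy)-8-prenylchroman-4-one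
Conditions: [Rh(OH)(cod)]2 (cat.), (S)-MeO-F12-BIPHEP, toluene/H2O, 30 °C; 28 in excess
Reagents that add atoms: none
Why: Hayashi–Miyaura rhodium-catalysed asymmetric 1,4-addition of an arylboronic acid to a chromone, in which the electron-poor chiral bisphosphine controls the face of aryl insertion at C2 and should give the (2S)-flavanone; fast protonation of the rhodium enolate in the aqueous medium counters ring opening.

**Step 13**
Reactants: 29 (2S)-flavanone
Product: 31 (2R,3R)-2-[3-geranyl-2,4-bis(methoxymethoxy)-5-prenylphenyl]-3-hydroxy-5,7-bis(methoxymethoxy)-8-prenylchroman-4-one, via sodium enolate 30 (not isolated)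
Conditions: NaHMDS, THF, −78 °C, short enolisation; 2-(phenylsulfonyl)-3-phenyloxaziridine, −78 °C; AcOH quench at −78 °C
Reagents that add atoms: 2-(phenylsulfonyl)-3-phenyloxaziridine, O=S(=O)(c1ccccc1)N1OC1c1ccccc1
Why: Davis enolate hydroxylation, in which the oxaziridine delivers oxygen to C3 on the face anti to the C2 aryl group (substrate control), should give the 2,3-trans isomer, which is also the more stable one; the descriptor at C2 changes from S to R only through the priority change, and the alkenes are inert to the reagent at −78 °C.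

**Step 14**
Reactants: 31 (2R,3R)-3-hydroxyflavanone tetrakis-MOM ether
Product: 32 (2R,3R)-2-(3-geranyl-2,4-dihydroxy-5-prenylphenyl)-3,5,7-trihydroxy-8-prenylchroman-4-one
Conditions: 3 M aq. HCl/MeOH, 45 °C, monitored and stopped at full conversion
Reagents that add atoms: none
Why: Acid-catalysed acetal exchange removes the four MOM groups under conditions customary for prenylated flavonoids; neither stereocentre is touched and the reaction is stopped before the phenols add to the prenyl alkenes.

**Compound list**
1 | 5-methylhex-4-enoic acid | CC(C)=CCCC(=O)O | starting material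
2 | ethoxyacetylene | C#COCC | starting material
3 | 5-methylhex-4-enoyl chloride | CC(C)=CCCC(=O)Cl | intermediate
4 | prenylketene (5-methylhexa-1,4-dien-1-one) | CC(C)=CCC=C=O | intermediate
5 | (±)-3-ethoxy-4-prenylcyclobut-2-en-1-one | CCOC1=CC(=O)C1CC=C(C)C | intermediate
6 | 3-ethoxy-4-prenylcyclobut-2-en-1-ol (racemic, mixture of diastereomers) | CCOC1=CC(O)C1CC=C(C)C | intermediate
7 | (±)-4-prenylcyclobut-2-en-1-one | O=C1C=CC1CC=C(C)C | intermediate
8 | geranyl bromide | CC(C)=CCC/C(C)=C/CBr | starting material
9 | ethynylmagnesium bromide | C#C[Mg]Br | starting material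
10 | (4E)-5,9-dimethyldeca-4,8-dien-1-yne | CC(C)=CCC/C(C)=C/CC#C | intermediate
11 | lithium (4E)-5,9-dimethyldeca-4,8-dien-1-yn-1-ide | CC(C)=CCC/C(C)=C/CC#C[Li] | intermediate
12 | lithium (4E)-5,9-dimethyldeca-4,8-dien-1-yn-1-olate | CC(C)=CCC/C(C)=C/CC#CO[Li] | intermediate
13 | [(4E)-5,9-dimethyldeca-4,8-dien-1-yn-1-yl]oxy(triisopropyl)silane | CC(C)=CCC/C(C)=C/CC#CO[Si](C(C)C)(C(C)C)C(C)C | intermediate
14 | (3E)-7-methylocta-1,3,6-trien-1-one | O=C=C/C=C/CC=C(C)C | intermediate
15 | (±)-2-geranyl-4-[(1E)-5-methylhexa-1,4-dienyl]-3-(triisopropylsilyloxy)cyclobut-2-en-1-one | O=C1C(C/C=C(\C)CCC=C(C)C)=C(O[Si](C(C)C)(C(C)C)C(C)C)C1/C=C/CC=C(C)C | intermediate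
16 | (3E,5E)-2-geranyl-9-methyl-3-(triisopropylsilyloxy)deca-1,3,5,8-tetraen-1-one | O=C=C(C/C=C(\C)CCC=C(C)C)/C(O[Si](C(C)C)(C(C)C)C(C)C)=C\C=C\CC=C(C)C | intermediate
17 | (±)-2-geranyl-6-prenyl-3-(triisopropylsilyloxy)cyclohexa-2,4-dien-1-one | O=C1C(C/C=C(\C)CCC=C(C)C)=C(O[Si](C(C)C)(C(C)C)C(C)C)C=CC1CC=C(C)C | intermediate
18 | 2-geranyl-6-prenyl-3-(triisopropylsilyloxy)phenol | CC(C)=CCC/C(C)=C/Cc1c(O)c(CC=C(C)C)ccc1O[Si](C(C)C)(C(C)C)C(C)C | intermediate
19 | 2-geranyl-4-prenylbenzene-1,3-diol | CC(C)=CCC/C(C)=C/Cc1c(O)c(CC=C(C)C)ccc1O | intermediate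
20 | 2-geranyl-1,3-bis(methoxymethoxy)-4-prenylbenzene | CC(C)=CCC/C(C)=C/Cc1c(OCOC)c(CC=C(C)C)ccc1OCOC | intermediate
21 | [3-geranyl-2,4-bis(methoxymethoxy)-5-prenylphenyl]lithium | [Li]c1cc(CC=C(C)C)c(OCOC)c(C/C=C(\C)CCC=C(C)C)c1OCOC | intermediate
22 | [3-geranyl-2,4-bis(methoxymethoxy)-5-prenylphenyl]boronic acid | OB(O)c1cc(CC=C(C)C)c(OCOC)c(C/C=C(\C)CCC=C(C)C)c1OCOC | intermediate
23 | 2,4,6-trihydroxyacetophenone | CC(=O)c1c(O)cc(O)cc1O | starting material
24 | prenyl bromide | CC(C)=CCBr | starting material
25 | 2,4,6-trihydroxy-3-prenylacetophenone | CC(=O)c1c(O)cc(O)c(CC=C(C)C)c1O | intermediate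
26 | 2-hydroxy-4,6-bis(methoxymethoxy)-3-prenylacetophenone | CC(=O)c1c(OCOC)cc(OCOC)c(CC=C(C)C)c1O | intermediate
27 | (E)-3-(dimethylamino)-1-[2-hydroxy-4,6-bis(methoxymethoxy)-3-prenylphenyl]prop-2-en-1-one | CN(C)/C=C/C(=O)c1c(OCOC)cc(OCOC)c(CC=C(C)C)c1O | intermediate
28 | 5,7-bis(methoxymethoxy)-8-prenyl-4H-chromen-4-one | O=c1ccoc2c(CC=C(C)C)c(OCOC)cc(OCOC)c12 | intermediate
29 | (2S)-2-[3-geranyl-2,4-bis(methoxymethoxy)-5-prenylphenyl]-5,7-bis(methoxymethoxy)-8-prenylchroman-4-one | CC(C)=CCC/C(C)=C/Cc1c(OCOC)c(CC=C(C)C)cc([C@H]2Oc3c(CC=C(C)C)c(OCOC)cc(OCOC)c3C(=O)C2)c1OCOC | intermediate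
30 | sodium enolate of 29 (C3=C4, C4–ONa; C2 unchanged) | CC(C)=CCC/C(C)=C/Cc1c(OCOC)c(CC=C(C)C)cc([C@H]2Oc3c(CC=C(C)C)c(OCOC)cc(OCOC)c3C(O[Na])=C2)c1OCOC | intermediate
31 | (2R,3R)-2-[3-geranyl-2,4-bis(methoxymethoxy)-5-prenylphenyl]-3-hydroxy-5,7-bis(methoxymethoxy)-8-prenylchroman-4-one | CC(C)=CCC/C(C)=C/Cc1c(OCOC)c(CC=C(C)C)cc([C@H]2Oc3c(CC=C(C)C)c(OCOC)cc(OCOC)c3C(=O)[C@@H]2O)c1OCOC | intermediate
32 | (2R,3R)-2-(3-geranyl-2,4-dihydroxy-5-prenylphenyl)-3,5,7-trihydroxy-8-prenylchroman-4-one | CC(C)=CCC/C(C)=C/Cc1c(O)c(CC=C(C)C)cc([C@H]2Oc3c(CC=C(C)C)c(O)cc(O)c3C(=O)[C@@H]2O)c1O | target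

**Step count.** Total: 14 steps. Longest linear sequence: 9 steps (steps 1, 2, 5, 6, 7, 8, 12, 13, 14; the branch through steps 3 and 4 is equally long).

**Steps most likely to fail**

Step 5. The vinylketene may dimerise or acylate the phenol as it forms faster than it adds to the siloxyalkyne, and the thermally labile cyclobutenone may polymerise before it opens. The fallback abandons ring construction for stepwise directed metalation. It sets out from geranyl bromide 8 and comes back at bis-MOM ether 20, so that steps 1 to 7 are not needed. Commercial 1,3-bis(methoxymethoxy)benzene F1 is lithiated between the two acetal oxygens (n-BuLi, THF, 0 °C) and alkylated with 8 (cat. CuI) to give 2-geranyl-1,3-bis(methoxymethoxy)benzene F2. A second ortho-lithiation (n-BuLi, TMEDA) at one of the two equivalent positions and alkylation with prenyl bromide 24 then gives 20.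

Step 12. Protodeboronation of the electron-rich ortho-alkoxy boronic acid may outrun insertion into the electron-rich chromone, and ring opening of the rhodium enolate may erode the enantiomeric purity. The fallback replaces the conjugate addition by a chalcone epoxide sequence. It sets out from 20 and 26 and comes back at target 32.
- 20 is lithiated as in step 8 and quenched with DMF to give 3-geranyl-2,4-bis(methoxymethoxy)-5-prenylbenzaldehyde F3.
- 26 is protected (NaH, MOMCl) to give 2,4,6-tris(methoxymethoxy)-3-prenylacetophenone F4.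
- Claisen–Schmidt condensation (KOH, EtOH) gives the (E)-chalcone F5.
- Juliá–Colonna epoxidation (poly-L-leucine, urea–H2O2, DBU, THF), a nucleophilic oxidation that spares the isolated alkenes, gives the (αR,βS)-epoxide F6.
- HCl in MeOH removes the MOM groups; the liberated 2'-hydroxyl should open the epoxide at the benzylic carbon with inversion, closing the C ring 2,3-trans to give 32.

Step 13. The enolate may expel the C-ring aryloxide (retro-oxa-Michael) and reclose with loss of configuration at C2, or it may add to the sulfonylimine by-product. The fallback avoids a free enolate. It sets out from 29 and comes back at 31. Soft enolisation (TMSOTf, Et3N, CH2Cl2, 0 °C) gives the 4-(trimethylsilyloxy)-2H-chromene F7. Oxidation of this enol silane with 2-(phenylsulfonyl)-3-phenyloxaziridine in CHCl3 at rt, conditions under which unactivated trisubstituted alkenes react only slowly, gives the 3-(trimethylsilyloxy)flavanone F8, again anti to the C2 aryl group. Brief treatment with dilute acid in THF gives 31.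

**Further compounds**
F1 | step 5 | 1,3-bis(methoxymethoxy)benzene | COCOc1cccc(OCOC)c1
F2 | step 5 | 2-geranyl-1,3-bis(methoxymethoxy)benzene | COCOc1cccc(OCOC)c1C/C=C(\C)CCC=C(C)C
F3 | step 12 | 3-geranyl-2,4-bis(methoxymethoxy)-5-prenylbenzaldehyde | O=Cc1cc(CC=C(C)C)c(OCOC)c(C/C=C(\C)CCC=C(C)C)c1OCOC
F4 | step 12 | 2,4,6-tris(methoxymethoxy)-3-prenylacetophenone | CC(=O)c1c(OCOC)cc(OCOC)c(CC=C(C)C)c1OCOC
F5 | step 12 | (E)-3-[3-geranyl-2,4-bis(methoxymethoxy)-5-prenylphenyl]-1-[2,4,6-tris(methoxymethoxy)-3-prenylphenyl]prop-2-en-1-one | O=C(/C=C/c1cc(CC=C(C)C)c(OCOC)c(C/C=C(\C)CCC=C(C)C)c1OCOC)c1c(OCOC)cc(OCOC)c(CC=C(C)C)c1OCOC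
F6 | step 12 | (αR,βS)-epoxide of chalcone F5 [(2R,3S)-oxiranyl ketone] | O=C([C@@H]1O[C@H]1c1cc(CC=C(C)C)c(OCOC)c(C/C=C(\C)CCC=C(C)C)c1OCOC)c1c(OCOC)cc(OCOC)c(CC=C(C)C)c1OCOC
F7 | step 13 | (2S)-2-[3-geranyl-2,4-bis(methoxymethoxy)-5-prenylphenyl]-5,7-bis(methoxymethoxy)-8-prenyl-4-(trimethylsilyloxy)-2H-chromene | CC(C)=CCC/C(C)=C/Cc1c(OCOC)c(CC=C(C)C)cc([C@H]2Oc3c(CC=C(C)C)c(OCOC)cc(OCOC)c3C(O[Si](C)(C)C)=C2)c1OCOC
F8 | step 13 | (2R,3R)-2-[3-geranyl-2,4-bis(methoxymethoxy)-5-prenylphenyl]-5,7-bis(methoxymethoxy)-8-prenyl-3-(trimethylsilyloxy)chroman-4-one | CC(C)=CCC/C(C)=C/Cc1c(OCOC)c(CC=C(C)C)cc([C@H]2Oc3c(CC=C(C)C)c(OCOC)cc(OCOC)c3C(=O)[C@@H]2O[Si](C)(C)C)c1OCOC
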